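| flask | left-handed substrate | right-handed substrate | gas | free catalyst | impurity | added ligand | remark | time |
|---|---|---|---|---|---|---|---|---|
| autumn | 0.50 M | 0.50 M | 24 mM (held) | 1 mM | 0.63 mM | 2.5 mM | run made earlier |  |
| dusk | 0.50 M | 0.50 M | 24 mM (held) | 1 mM | 0.63 mM | 5.6 mM | run made earlier |  |
| winter | 0.50 M | 0.50 M | 24 mM (held) | 0.50 mM | 0.63 mM | 3.7 mM | run made earlier |  |
| east | 0.50 M | 0.50 M | 24 mM (held) | 1.0 mM | 0.63 mM | 3.7 mM |  | 3.0 d |
| north-east | 0.50 M | 0.50 M | 24 mM (held) | 1.0 mM | 0.63 mM | 3.7 mM |  | 10 d |

| run | time / d | left-handed product / % | right-handed product / % |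
|---|---|---|---|
| autumn | 0.208 | 2.6 | 1.3 |
| autumn | 0.500 | 4.7 | 3.2 |
| autumn | 1.04 | 10.8 | 6.3 |
| autumn | 1.67 | 16.4 | 9.6 |
| autumn | 2.00 | 18.6 | 11.8 |
| autumn | 3.00 | 26.1 | 17.5 |
| autumn | 4.00 | 32.5 | 22.1 |
| dusk | 0.500 | 4.7 | 2.7 |
| dusk | 1.04 | 9.2 | 5.0 |
| dusk | 1.67 | 13.5 | 8.0 |
| dusk | 2.08 | 16.6 | 10.3 |
| dusk | 2.50 | 19.1 | 11.9 |
| dusk | 3.00 | 22.6 | 14.4 |
| dusk | 4.00 | 28.0 | 17.9 |
| winter | 0.333 | 1.4 | 0.5 |
| winter | 0.833 | 1.5 | 1.1 |
| winter | 1.67 | 1.8 | 0.8 |
| winter | 2.50 | 1.9 | 1.4 |
| winter | 4.00 | 2.0 | 0.9 |

(each reading ± 0.3 percentage points)

- free catalyst is single-handed; left-handed substrate and right-handed substrate are mirror images of each other, charged as a racemate, each of them at the stated concentration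
- the numbers in the tables scatter with a standard deviation of 0.3 percentage points
- at the start none of the gas is in solution
- an excess is the difference of the two amounts in percent of their sum
- an excess is below zero if the other one leads

- the winner by excess of left-handed product over right-handed product in the product; "neither" if no more than 2 percentage points parts them (east / north-east / neither)
- excess of left-handed product over right-handed product in the product at the end, east
- excess of left-handed product over right-handed product in the product at the end, north-east

**The pitfall.** Don't carry an excess from one reading to a later one. In autumn, the product excess goes from 26.3 % at 1.04 d to 19.0 % at 4.00 d, so it belongs to a moment, not a recipe.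

**One number.** Take each substrate's rest as a fraction of its own charge. Autumn's last reading leaves 35.0 % left-handed and 55.8 % right-handed. The selectivity factor s, the logarithm of the left-handed rest over that of the right-handed rest, reads 1.80. It says how many times faster, at equal amounts, the left-handed substrate reacts. Raise the right-handed rest to the power s and you have the left-handed rest; the product excess is the difference of the rests over the sum of the reacted fractions. Dusk, with 5.6 mM of added ligand, reads 1.85, so I carry s unchanged.

**Not enough.** The number s gives no clock. Winter, with free catalyst 0.50 mM below impurity 0.63 mM, has reacted just 2.90 % by 4.00 d. East holds 1.0 mM against 0.63 mM, like autumn and dusk, so I interpolate on added ligand.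

**My reckoning.** East lies 0.387 of the way from autumn to dusk, giving a right-handed rest of 67.4 % at 3.0 d, and through s an excess of 21.9 %. Assuming a first-order pace, I reckon north-east at a rest of 26.8 % and an excess of 10.7 %. In this reckoning east leads by 11 percentage points.

**The forecast.** It also picks east, but sits lower than my reckoning, at 21 % and 9 %: “The excess falls as the slower enantiomer catches up, so east wins.”

**The flask.** East gives 21.5 %, north-east 8.79 %, and east wins. North-east keeps 22 % of its right-handed substrate, against my 26.8 %. Through s, that simulated rest gives a left-handed rest of 6.46 %, where the flask holds 6.8 %, and an excess of 8.95 %.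

    reagent + free catalyst + left-handed substrate → free catalyst + left-handed product (k = 2690 M⁻² h⁻¹)
    reagent + free catalyst + right-handed substrate → free catalyst + right-handed product (k = 1520 M⁻² h⁻¹)
    free catalyst + impurity → spent catalyst (k = 1910 M⁻¹ h⁻¹)
    free catalyst + added ligand ⇌ idle complex, settled at all times (K = 183 M⁻¹)
    gas ⇌ reagent, rate k5*(csat - [reagent]) (kL = 0.670 h⁻¹)

**Later still.** Read east at 12 d: its right-handed rest of 15 % gives, through s, an excess of 6.45 %. The flask gives 6.39 %.

The earlier runs and the new flask are simulated on assumed constants.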